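**Retrosynthetic overview**

1. (2S,3S)-trans-δ-viniferin <= removal of four O-benzyl groups <= (E)-stilbene by Horner–Wadsworth–Emmons olefination of a C5 aldehyde on a (2S,3S)-2,3-diaryl-2,3-dihydrobenzofuran.
2. Dihydrobenzofuran <= one-operation ring expansion of an enantiopure trans-1,2-diaryloxirane by an aryne: the oxirane oxygen becomes O1 and bonds to C7a; the oxirane carbon carrying the resorcinol-type ring becomes C3 and bonds to C3a.
3. Enabling feature: O1–C2–C3 of the dihydrofuran ring is a trans-stilbene oxide minus one C–O bond (C3 is benzylic, so its C–O bond can ionise), and C7a/C3a are two neighbouring sp2 carbons of the benzo ring, which is an aryne; the trans-2,3-diaryl pattern maps onto a trans-epoxide from a Shi epoxidation.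
4. Shaping groups, all removed later: an aryl triflate on the C2 aryl ring (electronic switch so that C3–O breaks; later the 4-OH), a chlorine at C4 of the aryne (steers oxygen to C7a), a dioxolane at C5 (masked aldehyde).
5. Ring order: oxirane (step 4), then the dihydrofuran ring by ring expansion (step 9); all benzene rings are bought.

Key step: step 9

Remark: ring positions are cited in 2,3-dihydro-1-benzofuran numbering (O1, C2, C3, C3a, C4 to C7, C7a); it is assumed that the D-fructose-derived ketone gives the (R,R)-oxirane from the stilbene of step 3, as it does from trans-stilbene itself.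

**Step 1**
Reactants: 1 4-hydroxybenzaldehyde
Product: 2 4-formylphenyl trifluoromethanesulfonate
Conditions: Tf2O, pyridine, CH2Cl2, 0 °C to rt
Reagents that add atoms: trifluoromethanesulfonic anhydride, O=S(=O)(OS(=O)(=O)C(F)(F)F)C(F)(F)F
Why: O-sulfonylation of a phenol with triflic anhydride is routine and installs from the start the electron-poor sulfonate that also protects the future 4-hydroxyl.

**Step 2**
Reactants: 3 3,5-bis(benzyloxy)benzyl bromide
Product: 4 diethyl [3,5-bis(benzyloxy)benzyl]phosphonate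
Conditions: P(OEt)3 (neat), 140 °C
Reagents that add atoms: triethyl phosphite, CCOP(OCC)OCC
Why: Michaelis–Arbuzov reaction of a primary benzylic bromide, driven by loss of volatile bromoethane.

**Step 3**
Reactants: 4 diethyl [3,5-bis(benzyloxy)benzyl]phosphonate, 2 4-formylphenyl trifluoromethanesulfonate
Product: 5 4-{(E)-2-[3,5-bis(benzyloxy)phenyl]ethenyl}phenyl trifluoromethanesulfonate
Conditions: NaH, THF, 0 °C; then 2, 0 °C to rt
Reagents that add atoms: none
Why: Horner–Wadsworth–Emmons olefination of an aryl aldehyde with a benzylic phosphonate anion should give the (E)-stilbene, the preformed carbanion attacking the aldehyde far faster than the sulfonate.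

**Step 4**
Reactants: 5 4-{(E)-2-[3,5-bis(benzyloxy)phenyl]ethenyl}phenyl trifluoromethanesulfonate
Product: 6 4-{(2R,3R)-3-[3,5-bis(benzyloxy)phenyl]oxiran-2-yl}phenyl trifluoromethanesulfonate (trans-oxirane)
Conditions: 1,2:4,5-di-O-isopropylidene-β-D-erythro-2,3-hexodiulo-2,6-pyranose (D-fructose-derived ketone, 0.3 equiv), Oxone (2KHSO5·KHSO4·K2SO4), K2CO3, Bu4NHSO4, MeCN/CH2(OMe)2/aqueous Na2B4O7–Na2EDTA buffer, 0 °C
Reagents that add atoms: potassium peroxymonosulfate (active part of Oxone), [K+].[O-]S(=O)(=O)OO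
Why: Shi epoxidation, in which the chiral dioxirane formed in situ transfers oxygen to the trans-alkene through a spiro transition state and should give the (R,R)-oxirane, so that both stereocentres of the target are set here by the catalyst.

**Step 5**
Reactants: 7 2-chloro-4-hydroxybenzaldehyde
Product: 8 3-chloro-4-formylphenyl N-isopropylcarbamate
Conditions: iPrNCO, Et3N (cat.), CH2Cl2, rt
Reagents that add atoms: isopropyl isocyanate, CC(C)N=C=O
Why: Base-catalysed addition of the phenol to an isocyanate gives the secondary carbamate that later directs ortho-lithiation and can be removed under mild base.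

**Step 6**
Reactants: 8 3-chloro-4-formylphenyl N-isopropylcarbamate
Product: 9 3-chloro-4-(1,3-dioxolan-2-yl)phenyl N-isopropylcarbamate
Conditions: HOCH2CH2OH, p-TsOH·H2O (cat.), toluene, reflux, Dean–Stark trap
Reagents that add atoms: ethylene glycol, OCCO
Why: Acid-catalysed acetalisation with azeotropic removal of water masks the aldehyde against the organolithium and fluoride steps that follow.

**Step 7**
Reactants: 9 3-chloro-4-(1,3-dioxolan-2-yl)phenyl N-isopropylcarbamate
Product: 13 3-chloro-4-(1,3-dioxolan-2-yl)-2-(trimethylsilyl)phenyl N-isopropylcarbamate, via N-silyl carbamate 10 (not isolated), via aryllithium 11 (not isolated), via N-silyl ortho-silyl carbamate 12 (not isolated)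
Conditions: TBSOTf (1.05 equiv), TMEDA, Et2O, 0 °C to rt; then n-BuLi, TMEDA, −78 °C; then Me3SiCl, −78 °C to rt; aqueous NH4Cl/MeOH work-up
Reagents that add atoms: chlorotrimethylsilane, C[Si](C)(C)Cl
Why: Directed ortho-metalation, in which the N-silylated carbamate and the chlorine together acidify the ring C–H lying between them so that lithiation and silylation should occur only there, the N–Si bond being lost on work-up and the small excess of silyl triflate sparing the dioxolane.

**Step 8**
Reactants: 13 3-chloro-4-(1,3-dioxolan-2-yl)-2-(trimethylsilyl)phenyl N-isopropylcarbamate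
Product: 15 3-chloro-4-(1,3-dioxolan-2-yl)-2-(trimethylsilyl)phenyl trifluoromethanesulfonate, via silyl phenol 14 (not isolated)
Conditions: DBU, Et2NH, MeCN, 40 °C; then PhNTf2, rt
Reagents that add atoms: N-phenylbis(trifluoromethanesulfonimide), O=S(=O)(N(c1ccccc1)S(=O)(=O)C(F)(F)F)C(F)(F)F
Why: Base-induced elimination of the N–H carbamate (the isocyanate is trapped by diethylamine as a urea) frees the phenoxide, which is triflated in the same flask to give the ortho-silylaryl triflate aryne precursor.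

**Step 9**
Reactants: 6 4-{(2R,3R)-3-[3,5-bis(benzyloxy)phenyl]oxiran-2-yl}phenyl trifluoromethanesulfonate, 15 3-chloro-4-(1,3-dioxolan-2-yl)-2-(trimethylsilyl)phenyl trifluoromethanesulfonate
Product: 18 4-{(2S,3S)-3-[3,5-bis(benzyloxy)phenyl]-4-chloro-5-(1,3-dioxolan-2-yl)-2,3-dihydro-1-benzofuran-2-yl}phenyl trifluoromethanesulfonate, via 3-chloro-4-(1,3-dioxolan-2-yl)benzyne 16 (not isolated), via aryl anion oxiranium zwitterion 17 (not isolated)
Conditions: CsF, MeCN/toluene (1:2), 40 °C, 15 (2.5 equiv) added slowly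
Reagents that add atoms: none
Why: Proposed new method: fluoride removes the silyl group of 15 and triflate departs to give aryne 16; the oxirane oxygen of 6 adds to the aryne carbon that becomes C7a, and in the resulting aryl anion/O-aryloxiranium zwitterion 17 the C–O bond to the carbon carrying the bis(benzyloxy)phenyl ring ionises while the neighbouring aryl anion (future C3a) collapses onto that carbon (future C3), so that the O1–C7a and C3–C3a bonds are both made in one operation. The closest known reaction type is the fluoride-induced insertion of arynes from ortho-silylaryl triflates into a C–O bond of styrene oxide, which gives 2,3-dihydrobenzofurans; its use on an enantiopure trans-1,2-diaryloxirane with transfer of configuration is what is new. The dihydrofuran ring, the only ring closed, arises by ring expansion of the oxirane in a formally 5-endo-tet closure, which cannot be a back-side displacement and should therefore run as a front-side, ion-pair-type collapse. No stereocentre is made from nothing: C2 is not touched and keeps the configuration from step 4, and C3 is re-formed with retention because the carbanion sits on the face from which the oxygen leaves, the trans arrangement also being the one the C2 aryl group enforces should the ion pair live long enough to rotate. Three selectivities are needed and are built into the substrates: oxygen attack at C7a is secured by the chlorine at C4, since a 3-haloaryne is attacked at the carbon remote from the halogen so that the anion develops next to it; cleavage of C3–O and not C2–O is secured by the para-triflate, which makes the benzylic position of its own ring much the poorer cation; and C–C collapse ahead of protonation of the aryl anion is favoured by the absence of N–H or O–H groups and by a medium of low acidity.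

**Step 10**
Reactants: 18 4-{(2S,3S)-3-[3,5-bis(benzyloxy)phenyl]-4-chloro-5-(1,3-dioxolan-2-yl)-2,3-dihydro-1-benzofuran-2-yl}phenyl trifluoromethanesulfonate
Product: 19 4-{(2S,3S)-3-[3,5-bis(benzyloxy)phenyl]-4-chloro-5-(1,3-dioxolan-2-yl)-2,3-dihydro-1-benzofuran-2-yl}phenol
Conditions: Et4NOH (20% aqueous), 1,4-dioxane, rt; aqueous NH4Cl work-up
Reagents that add atoms: none
Why: Hydroxide attacks sulfur of the aryl triflate (S–O cleavage) and frees the 4-hydroxyl of the target while acetal, benzyl ethers and aryl chloride are inert, which also removes the sulfonate before the palladium step that would otherwise reduce it.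

**Step 11**
Reactants: 19 4-{(2S,3S)-3-[3,5-bis(benzyloxy)phenyl]-4-chloro-5-(1,3-dioxolan-2-yl)-2,3-dihydro-1-benzofuran-2-yl}phenol
Product: 21 (2S,3S)-3-[3,5-bis(benzyloxy)phenyl]-2-(4-hydroxyphenyl)-2,3-dihydro-1-benzofuran-5-carbaldehyde, via dechlorinated acetal 20 (not isolated)
Conditions: Pd(OAc)2 (5 mol %), XPhos (2-dicyclohexylphosphino-2',4',6'-triisopropylbiphenyl, 10 mol %), HCO2Na, DMF/H2O, 90 °C; then 2 M HCl, THF, rt
Reagents that add atoms: water, O
Why: Palladium-catalysed hydrodehalogenation, in which zerovalent palladium carrying the bulky biarylphosphine inserts into the hindered C4–Cl bond and formate delivers the hydride, removes the temporary chlorine without touching benzyl ethers, after which dilute acid hydrolyses the dioxolane and can only return C2 to the trans arrangement it already has.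

**Step 12**
Reactants: 21 (2S,3S)-3-[3,5-bis(benzyloxy)phenyl]-2-(4-hydroxyphenyl)-2,3-dihydro-1-benzofuran-5-carbaldehyde, 4 diethyl [3,5-bis(benzyloxy)benzyl]phosphonate
Product: 22 4-{(2S,3S)-3-[3,5-bis(benzyloxy)phenyl]-5-{(E)-2-[3,5-bis(benzyloxy)phenyl]ethenyl}-2,3-dihydro-1-benzofuran-2-yl}phenol
Conditions: KOtBu (3 equiv), THF, 0 °C to rt
Reagents that add atoms: none
Why: Horner–Wadsworth–Emmons olefination with the same benzylic phosphonate should give the (E)-stilbene, the free phenol only consuming one equivalent of base and the stereocentres not being involved.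

**Step 13**
Reactants: 22 4-{(2S,3S)-3-[3,5-bis(benzyloxy)phenyl]-5-{(E)-2-[3,5-bis(benzyloxy)phenyl]ethenyl}-2,3-dihydro-1-benzofuran-2-yl}phenol
Product: 23 (2S,3S)-trans-δ-viniferin, 5-{(2S,3S)-5-[(E)-2-(3,5-dihydroxyphenyl)ethenyl]-2-(4-hydroxyphenyl)-2,3-dihydro-1-benzofuran-3-yl}benzene-1,3-diol
Conditions: BCl3 (1 M in CH2Cl2), pentamethylbenzene, CH2Cl2, −78 °C; then MeOH
Reagents that add atoms: none
Why: Lewis-acid cleavage of aryl benzyl ethers at low temperature with pentamethylbenzene as a Friedel–Crafts trap for the benzyl cations should free all four phenols without alkylating the electron-rich rings or the stilbene and without touching C2 or C3.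

**Compound list**

1 | 4-hydroxybenzaldehyde | O=Cc1ccc(O)cc1 | starting material
2 | 4-formylphenyl trifluoromethanesulfonate | O=Cc1ccc(OS(=O)(=O)C(F)(F)F)cc1 | intermediate
3 | 3,5-bis(benzyloxy)benzyl bromide | BrCc1cc(OCc2ccccc2)cc(OCc2ccccc2)c1 | starting material
4 | diethyl [3,5-bis(benzyloxy)benzyl]phosphonate | CCOP(=O)(OCC)Cc1cc(OCc2ccccc2)cc(OCc2ccccc2)c1 | intermediate
5 | 4-{(E)-2-[3,5-bis(benzyloxy)phenyl]ethenyl}phenyl trifluoromethanesulfonate | O=S(=O)(Oc1ccc(/C=C/c2cc(OCc3ccccc3)cc(OCc3ccccc3)c2)cc1)C(F)(F)F | intermediate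
6 | 4-{(2R,3R)-3-[3,5-bis(benzyloxy)phenyl]oxiran-2-yl}phenyl trifluoromethanesulfonate | O=S(=O)(Oc1ccc([C@H]2O[C@@H]2c2cc(OCc3ccccc3)cc(OCc3ccccc3)c2)cc1)C(F)(F)F | intermediate
7 | 2-chloro-4-hydroxybenzaldehyde | O=Cc1ccc(O)cc1Cl | starting material
8 | 3-chloro-4-formylphenyl N-isopropylcarbamate | CC(C)NC(=O)Oc1ccc(C=O)c(Cl)c1 | intermediate
9 | 3-chloro-4-(1,3-dioxolan-2-yl)phenyl N-isopropylcarbamate | CC(C)NC(=O)Oc1ccc(C2OCCO2)c(Cl)c1 | intermediate
10 | 3-chloro-4-(1,3-dioxolan-2-yl)phenyl N-(tert-butyldimethylsilyl)-N-isopropylcarbamate | CC(C)N(C(=O)Oc1ccc(C2OCCO2)c(Cl)c1)[Si](C)(C)C(C)(C)C | intermediate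
11 | 2-lithio derivative of 10 (lithium on the ring carbon between the carbamate oxygen and chlorine) | CC(C)N(C(=O)Oc1ccc(C2OCCO2)c(Cl)c1[Li])[Si](C)(C)C(C)(C)C | intermediate
12 | 3-chloro-4-(1,3-dioxolan-2-yl)-2-(trimethylsilyl)phenyl N-(tert-butyldimethylsilyl)-N-isopropylcarbamate | CC(C)N(C(=O)Oc1ccc(C2OCCO2)c(Cl)c1[Si](C)(C)C)[Si](C)(C)C(C)(C)C | intermediate
13 | 3-chloro-4-(1,3-dioxolan-2-yl)-2-(trimethylsilyl)phenyl N-isopropylcarbamate | CC(C)NC(=O)Oc1ccc(C2OCCO2)c(Cl)c1[Si](C)(C)C | intermediate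
14 | 3-chloro-4-(1,3-dioxolan-2-yl)-2-(trimethylsilyl)phenol | Oc1ccc(C2OCCO2)c(Cl)c1[Si](C)(C)C | intermediate
15 | 3-chloro-4-(1,3-dioxolan-2-yl)-2-(trimethylsilyl)phenyl trifluoromethanesulfonate | O=S(=O)(Oc1ccc(C2OCCO2)c(Cl)c1[Si](C)(C)C)C(F)(F)F | intermediate
16 | 3-chloro-4-(1,3-dioxolan-2-yl)benzyne (formal triple bond between the former C–OTf and C–SiMe3 carbons) | ClC1=C(C2OCCO2)C=CC#C1 | intermediate
17 | O-aryloxiranium zwitterion: oxirane oxygen of 6 bonded to the aryne carbon remote from chlorine, carbanion on the ring carbon between oxygen and chlorine | O=S(=O)(Oc1ccc([C@H]2[O+]([C@@H]2c2cc(OCc3ccccc3)cc(OCc3ccccc3)c2)c2ccc(C3OCCO3)c(Cl)[c-]2)cc1)C(F)(F)F | intermediate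
18 | 4-{(2S,3S)-3-[3,5-bis(benzyloxy)phenyl]-4-chloro-5-(1,3-dioxolan-2-yl)-2,3-dihydro-1-benzofuran-2-yl}phenyl trifluoromethanesulfonate | O=S(=O)(Oc1ccc([C@H]2Oc3ccc(C4OCCO4)c(Cl)c3[C@@H]2c2cc(OCc3ccccc3)cc(OCc3ccccc3)c2)cc1)C(F)(F)F | intermediate
19 | 4-{(2S,3S)-3-[3,5-bis(benzyloxy)phenyl]-4-chloro-5-(1,3-dioxolan-2-yl)-2,3-dihydro-1-benzofuran-2-yl}phenol | Oc1ccc([C@H]2Oc3ccc(C4OCCO4)c(Cl)c3[C@@H]2c2cc(OCc3ccccc3)cc(OCc3ccccc3)c2)cc1 | intermediate
20 | 4-{(2S,3S)-3-[3,5-bis(benzyloxy)phenyl]-5-(1,3-dioxolan-2-yl)-2,3-dihydro-1-benzofuran-2-yl}phenol | Oc1ccc([C@H]2Oc3ccc(C4OCCO4)cc3[C@@H]2c2cc(OCc3ccccc3)cc(OCc3ccccc3)c2)cc1 | intermediate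
21 | (2S,3S)-3-[3,5-bis(benzyloxy)phenyl]-2-(4-hydroxyphenyl)-2,3-dihydro-1-benzofuran-5-carbaldehyde | Oc1ccc([C@H]2Oc3ccc(C=O)cc3[C@@H]2c2cc(OCc3ccccc3)cc(OCc3ccccc3)c2)cc1 | intermediate
22 | 4-{(2S,3S)-3-[3,5-bis(benzyloxy)phenyl]-5-{(E)-2-[3,5-bis(benzyloxy)phenyl]ethenyl}-2,3-dihydro-1-benzofuran-2-yl}phenol | Oc1ccc([C@H]2Oc3ccc(/C=C/c4cc(OCc5ccccc5)cc(OCc5ccccc5)c4)cc3[C@@H]2c2cc(OCc3ccccc3)cc(OCc3ccccc3)c2)cc1 | intermediate
23 | (2S,3S)-trans-δ-viniferin | Oc1ccc([C@H]2Oc3ccc(/C=C/c4cc(O)cc(O)c4)cc3[C@@H]2c2cc(O)cc(O)c2)cc1 | target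

**Totals and risks**

Total number of steps: 13. Longest linear sequence: 9 steps (steps 5, 6, 7, 8, 9, 10, 11, 12 and 13, from 7 to 23).

Steps most likely to fail:

1. Step 9 (Proposed new method). The oxirane oxygen is a weak, hindered nucleophile, so the aryne may be lost to fluoride, to the acetal oxygens of its own precursor or to self-condensation before it is captured. Inside the zwitterion, proton transfer from an oxiranium C–H to the aryl anion, a hydride shift after C–O ionisation, or loss of chloride from the ortho-chloroaryl anion may outrun C–C bond formation. Ionisation on the wrong side would give the regioisomeric ring. The fallback uses only known reaction types, sets out from stilbene 5 and comes back to the route at aldehyde 21. Shi epoxidation of 5 with the enantiomeric ketone (made from L-sorbose) would give 4-{(2S,3S)-3-[3,5-bis(benzyloxy)phenyl]oxiran-2-yl}phenyl trifluoromethanesulfonate F1. Commercial 3-bromo-4-fluorobenzaldehyde would be acetalised with ethylene glycol and p-TsOH to 2-(3-bromo-4-fluorophenyl)-1,3-dioxolane F2 and converted by bromine–magnesium exchange with iPrMgCl·LiCl into [5-(1,3-dioxolan-2-yl)-2-fluorophenyl]magnesium chloride F3. Opening of F1 by F3 with catalytic CuI (THF, −30 to 0 °C) should proceed with inversion at the benzylic carbon carrying the bis(benzyloxy)phenyl ring, the triflate again disfavouring attack next to its own ring, to give 4-{(1R,2S)-2-[3,5-bis(benzyloxy)phenyl]-2-[5-(1,3-dioxolan-2-yl)-2-fluorophenyl]-1-hydroxyethyl}phenyl trifluoromethanesulfonate F4. NaH in DMF would close the ring by intramolecular SNAr of the alkoxide on the aryl fluoride to the cis compound 4-{(2R,3S)-3-[3,5-bis(benzyloxy)phenyl]-5-(1,3-dioxolan-2-yl)-2,3-dihydro-1-benzofuran-2-yl}phenyl trifluoromethanesulfonate F5, and Et4NOH would free 4-{(2R,3S)-3-[3,5-bis(benzyloxy)phenyl]-5-(1,3-dioxolan-2-yl)-2,3-dihydro-1-benzofuran-2-yl}phenol F6. Aqueous HCl in THF would then hydrolyse the acetal and, through reversible opening of the C2–O1 bond to the quinone-methide-type cation that the free 4-hydroxyphenyl group allows, equilibrate C2 to the more stable trans isomer, which is 21. In this sequence C3 is fixed by the stereospecific epoxide opening and C2 is corrected thermodynamically.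

2. Step 13. While four benzyl groups are removed, the Lewis acid may ionise the C2–O1 bond or trigger cationic cyclisation and oligomerisation of the electron-rich stilbene, and benzyl cations that escape the trap may C-alkylate the product. The fallback sets out from aldehyde 21 and comes back at target 23; it removes the benzyl groups before the alkene exists and finishes with fluoride-labile groups. Hydrogenolysis of 21 (H2, Pd/C, EtOAc) would give (2S,3S)-3-(3,5-dihydroxyphenyl)-2-(4-hydroxyphenyl)-2,3-dihydro-1-benzofuran-5-carbaldehyde F7, and TBSCl/imidazole would give (2S,3S)-3-[3,5-bis(tert-butyldimethylsilyloxy)phenyl]-2-[4-(tert-butyldimethylsilyloxy)phenyl]-2,3-dihydro-1-benzofuran-5-carbaldehyde F8. Phosphonate 4 would be hydrogenolysed in the same way to diethyl (3,5-dihydroxybenzyl)phosphonate F9 and silylated to diethyl [3,5-bis(tert-butyldimethylsilyloxy)benzyl]phosphonate F10. Horner–Wadsworth–Emmons olefination of F8 with F10 (NaH, THF) would give penta-O-(tert-butyldimethylsilyl)-(2S,3S)-trans-δ-viniferin F11, from which Bu4NF buffered with AcOH would release 23 without any Lewis acid.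

3. Step 12. Deprotonation of the free phenol gives a phenoxide that can expel the aryloxide at C2 (quinone methide formation); reclosure could erode the trans relationship, and proton loss at C3 from the opened form would destroy the ring. The fallback sets out from aldehyde 21 and comes back at 22; it masks the phenol during the olefination. TBSCl/imidazole would give (2S,3S)-3-[3,5-bis(benzyloxy)phenyl]-2-[4-(tert-butyldimethylsilyloxy)phenyl]-2,3-dihydro-1-benzofuran-5-carbaldehyde F12. Olefination with 4 (NaH, THF) would give tert-butyl{4-[(2S,3S)-3-[3,5-bis(benzyloxy)phenyl]-5-{(E)-2-[3,5-bis(benzyloxy)phenyl]ethenyl}-2,3-dihydro-1-benzofuran-2-yl]phenoxy}dimethylsilane F13, and Bu4NF in THF at 0 °C would return 22.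

**Further compounds**

F1 | step 9 | 4-{(2S,3S)-3-[3,5-bis(benzyloxy)phenyl]oxiran-2-yl}phenyl trifluoromethanesulfonate | O=S(=O)(Oc1ccc([C@@H]2O[C@H]2c2cc(OCc3ccccc3)cc(OCc3ccccc3)c2)cc1)C(F)(F)F
F2 | step 9 | 2-(3-bromo-4-fluorophenyl)-1,3-dioxolane | Fc1ccc(C2OCCO2)cc1Br
F3 | step 9 | [5-(1,3-dioxolan-2-yl)-2-fluorophenyl]magnesium chloride | Fc1ccc(C2OCCO2)cc1[Mg]Cl
F4 | step 9 | 4-{(1R,2S)-2-[3,5-bis(benzyloxy)phenyl]-2-[5-(1,3-dioxolan-2-yl)-2-fluorophenyl]-1-hydroxyethyl}phenyl trifluoromethanesulfonate | O=S(=O)(Oc1ccc([C@H](O)[C@@H](c2cc(OCc3ccccc3)cc(OCc3ccccc3)c2)c2cc(C3OCCO3)ccc2F)cc1)C(F)(F)F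
F5 | step 9 | 4-{(2R,3S)-3-[3,5-bis(benzyloxy)phenyl]-5-(1,3-dioxolan-2-yl)-2,3-dihydro-1-benzofuran-2-yl}phenyl trifluoromethanesulfonate | O=S(=O)(Oc1ccc([C@@H]2Oc3ccc(C4OCCO4)cc3[C@@H]2c2cc(OCc3ccccc3)cc(OCc3ccccc3)c2)cc1)C(F)(F)F
F6 | step 9 | 4-{(2R,3S)-3-[3,5-bis(benzyloxy)phenyl]-5-(1,3-dioxolan-2-yl)-2,3-dihydro-1-benzofuran-2-yl}phenol | Oc1ccc([C@@H]2Oc3ccc(C4OCCO4)cc3[C@@H]2c2cc(OCc3ccccc3)cc(OCc3ccccc3)c2)cc1
F7 | step 13 | (2S,3S)-3-(3,5-dihydroxyphenyl)-2-(4-hydroxyphenyl)-2,3-dihydro-1-benzofuran-5-carbaldehyde | Oc1ccc([C@H]2Oc3ccc(C=O)cc3[C@@H]2c2cc(O)cc(O)c2)cc1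
F8 | step 13 | (2S,3S)-3-[3,5-bis(tert-butyldimethylsilyloxy)phenyl]-2-[4-(tert-butyldimethylsilyloxy)phenyl]-2,3-dihydro-1-benzofuran-5-carbaldehyde | CC(C)(C)[Si](C)(C)Oc1ccc([C@H]2Oc3ccc(C=O)cc3[C@@H]2c2cc(O[Si](C)(C)C(C)(C)C)cc(O[Si](C)(C)C(C)(C)C)c2)cc1
F9 | step 13 | diethyl (3,5-dihydroxybenzyl)phosphonate | CCOP(=O)(OCC)Cc1cc(O)cc(O)c1
F10 | step 13 | diethyl [3,5-bis(tert-butyldimethylsilyloxy)benzyl]phosphonate | CCOP(=O)(OCC)Cc1cc(O[Si](C)(C)C(C)(C)C)cc(O[Si](C)(C)C(C)(C)C)c1
F11 | step 13 | penta-O-(tert-butyldimethylsilyl)-(2S,3S)-trans-δ-viniferin | CC(C)(C)[Si](C)(C)Oc1ccc([C@H]2Oc3ccc(/C=C/c4cc(O[Si](C)(C)C(C)(C)C)cc(O[Si](C)(C)C(C)(C)C)c4)cc3[C@@H]2c2cc(O[Si](C)(C)C(C)(C)C)cc(O[Si](C)(C)C(C)(C)C)c2)cc1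
F12 | step 12 | (2S,3S)-3-[3,5-bis(benzyloxy)phenyl]-2-[4-(tert-butyldimethylsilyloxy)phenyl]-2,3-dihydro-1-benzofuran-5-carbaldehyde | CC(C)(C)[Si](C)(C)Oc1ccc([C@H]2Oc3ccc(C=O)cc3[C@@H]2c2cc(OCc3ccccc3)cc(OCc3ccccc3)c2)cc1
F13 | step 12 | tert-butyl{4-[(2S,3S)-3-[3,5-bis(benzyloxy)phenyl]-5-{(E)-2-[3,5-bis(benzyloxy)phenyl]ethenyl}-2,3-dihydro-1-benzofuran-2-yl]phenoxy}dimethylsilane | CC(C)(C)[Si](C)(C)Oc1ccc([C@H]2Oc3ccc(/C=C/c4cc(OCc5ccccc5)cc(OCc5ccccc5)c4)cc3[C@@H]2c2cc(OCc3ccccc3)cc(OCc3ccccc3)c2)cc1
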